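The route closes the seven-membered ring D last, across C16–C17 (Cn = nth non-hydrogen atom of the target SMILES). This is the only CH2–CH2 bond of that ring and lies between the tertiary carbinol C14 and C18. One ring-closing metathesis joins a C14 vinyl carbinol to a C18 vinyl group, forms the C16=C17 alkene and completes the pentacycle without touching any of the ten stereocentres. Its precursor is a seco diene in which the West tricycle (rings A–C) and the East ring E are already linked through the C30–C28 ketone. The C22 hydroxyl is carried as a benzyl ether, so that C28 can be oxidised selectively; the final hydrogenation removes it.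

Key step: step 26

Remark: rings follow the target SMILES (A: C3–C6, C8, C33; B: C6, C8–C11, C32; C: C11, C13, C14, C30–C32; D: C14, C16–C18, C26, C28, C30; E: C18, C19, C22, C24–C26).
Remark: racemic compounds (5–7, 14, 15, 18–20) are drawn as the enantiomer that is carried on; the two Diels–Alder products are resolved in steps 5 and 15.
Remark: the carbinol centre C28 of 30, 31, 33 and 34 is drawn without a descriptor, because both epimers converge in step 25.

Step 1
Reactants: 1 4-methylpent-1-en-3-ol
Product: 2 4-methylpent-1-en-3-one
Conditions: activated MnO2, CH2Cl2, rt; filtration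
Reagents that add atoms: none
Why: Allylic alcohol oxidation with MnO2 is selective for the carbinol next to the alkene and lets the volatile enone be obtained by simple filtration.

Step 2
Reactants: 2 4-methylpent-1-en-3-one
Product: 3 tert-butyldimethylsilyl enol ether diene (3-silyloxy-4-methylpenta-1,3-diene)
Conditions: t-BuMe2SiOTf, Et3N, Et2O, 0 °C
Reagents that add atoms: tert-butyldimethylsilyl triflate, CC(C)(C)[Si](C)(C)OS(=O)(=O)C(F)(F)F
Why: Silyl enol ether formation by soft enolization can only occur at the isopropyl methine, the single enolizable position, so the cross-conjugated 2-silyloxy diene is the only possible product.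

Step 3
Reactants: 3 silyloxy diene; 4 citraconic anhydride
Product: 5 racemic cis-fused anhydride (ring E with C26 methyl and H-18 cis, silyl enol ether at C22)
Conditions: toluene, 80 °C, sealed vessel, trace 2,6-di-tert-butyl-4-methylphenol
Reagents that add atoms: none
Why: Thermal Diels–Alder reaction in which the nucleophilic CMe2 terminus of the diene bonds to the unsubstituted alkene carbon of the anhydride for both electronic and steric reasons, while suprafacial addition to the cyclic cis dienophile fixes the C26 methyl and H-18 on the same face, so that C28 and C17 are cis on ring E.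

Step 4
Reactants: 5 racemic cis-fused anhydride
Product: 7 racemic keto lactone (C17 lactone carbonyl, C28 as OCH2, C22 ketone), via lactone silyl enol ether 6 (not isolated)
Conditions: NaBH4, THF, 0 °C to rt; then 2 M HCl, THF, rt
Reagents that add atoms: none
Why: Borohydride reduction of a cyclic anhydride to a lactone, which for anhydrides with one fully substituted α-carbon normally takes place at the carbonyl on that carbon (C28), followed by acid-promoted lactonization and hydrolysis of the silyl enol ether.

Step 5
Reactants: 7 racemic keto lactone
Product: 8 hydroxy lactone, C22 (R), hydroxyl cis to C17 and C28, single enantiomer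
Conditions: (S)-2-methyl-CBS-oxazaborolidine (15 mol%), BH3·SMe2 (0.55 equiv), toluene, −20 °C; MeOH quench; chromatography to remove unreacted ketone, then recrystallization
Reagents that add atoms: none
Why: Corey–Bakshi–Shibata reduction run as a kinetic resolution, because the (S)-catalyst gives the (R)-carbinol when the quaternary C19 side is the large group, and only in the enantiomer drawn does this coincide with the substrate's own preference for axial hydride attack on the face opposite the lactone bridge, so that enantiomer should be reduced much faster and C22 is set with the hydroxyl cis to C17 and C28.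

Step 6
Reactants: 8 hydroxy lactone
Product: 9 C22 benzyl ether lactone
Conditions: benzyl 2,2,2-trichloroacetimidate, TfOH (5 mol%), CH2Cl2/cyclohexane, 0 °C to rt
Reagents that add atoms: benzyl 2,2,2-trichloroacetimidate, ClC(Cl)(Cl)C(=N)OCc1ccccc1
Why: Acid-catalysed benzylation with the trichloroacetimidate needs no base, so the lactone and its α-stereocentre C18 are not endangered, and the ether will mask O-22 during the later oxidation at C28.

Step 7
Reactants: 9 benzyl ether lactone
Product: 10 lactol (mixture of anomers at C17)
Conditions: i-Bu2AlH, CH2Cl2, −78 °C; aqueous potassium sodium tartrate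
Reagents that add atoms: none
Why: Partial reduction of a γ-lactone with i-Bu2AlH stops at the lactol, because the tetrahedral aluminium hemiacetal does not collapse at −78 °C.

Step 8
Reactants: 10 lactol
Product: 11 alkenol (C18 vinyl, C28 hydroxymethyl)
Conditions: Ph3PCH3Br, KOtBu, THF, 0 °C to rt
Reagents that add atoms: methyltriphenylphosphonium bromide, C[P+](c1ccccc1)(c1ccccc1)c1ccccc1.[Br-]
Why: Wittig methylenation of the lactol through its open hydroxy aldehyde form turns C17 into the C18 vinyl group and releases C28 as the primary alcohol, and H-18 lies between two quaternary carbons, so it should not epimerize.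

Step 9
Reactants: 11 alkenol
Product: 12 East aldehyde (C28 formyl on quaternary C26, C18 vinyl, C22 benzyl ether)
Conditions: Dess–Martin periodinane, NaHCO3, CH2Cl2, 0 °C to rt
Reagents that add atoms: none
Why: Dess–Martin oxidation of the neopentyl primary alcohol gives an aldehyde that cannot enolize because C26 is quaternary, so no stereocentre is at risk.

Step 10
Reactants: 3 silyloxy diene; 13 2-methylcyclohex-2-en-1-one
Product: 14 racemic cis-fused bicyclic ketone (rings A and B, C32 ketone, silyl enol ether at C3)
Conditions: AlBr3/AlMe3 (10:1, 0.3 equiv), toluene/CH2Cl2, −5 °C; then pyridine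
Reagents that add atoms: none
Why: Lewis-acid-catalysed Diels–Alder reaction of a 2-silyloxy diene with a 2-methylcycloalkenone, in which the CMe2 terminus adds to the enone β-carbon so that the silyloxy carbon ends para to C6, and suprafacial addition across the ring alkene makes the A/B fusion cis with the C7 methyl and H-8 on one face.

Step 11
Reactants: 14 racemic bicyclic ketone
Product: 15 racemic enol triflate (C32=C11)
Conditions: PhNTf2, KN(SiMe3)2, THF, −78 to 0 °C
Reagents that add atoms: N-phenyl-bis(trifluoromethanesulfonimide), O=S(=O)(N(c1ccccc1)S(=O)(=O)C(F)(F)F)C(F)(F)F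
Why: Enol triflate formation is regiospecific because the ketone can enolize only toward C11 (C6 is quaternary), and the silyl enol ether keeps the ring A carbonyl masked meanwhile.

Step 12
Reactants: 15 racemic enol triflate; 16 2-(2-bromoethyl)-2-methyl-1,3-dioxolane
Product: 18 racemic coupled diene (masked 3-oxobutyl chain C31–C30–C14–C13 on C32), via alkylzinc bromide 17 (not isolated)
Conditions: 16, Zn dust, LiCl, THF, 50 °C; then 15, PdCl2(dppf) (5 mol%), THF, 60 °C
Reagents that add atoms: none
Why: Negishi coupling of a primary alkylzinc reagent with the enol triflate attaches the four-carbon chain at C32, the chelating diphosphine suppressing β-hydride elimination.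

Step 13
Reactants: 18 racemic coupled diene
Product: 19 racemic ring A ketone (C3)
Conditions: Bu4NF, AcOH, THF, 0 °C
Reagents that add atoms: none
Why: Buffered fluoride cleaves the silyl enol ether to the ketone and leaves the ketal and the trisubstituted alkene untouched.

Step 14
Reactants: 19 racemic ring A ketone
Product: 20 racemic C3 alcohol (hydroxyl cis to the C7 methyl)
Conditions: Li, liquid NH3, THF, EtOH, −78 °C; NH4Cl
Reagents that add atoms: none
Why: Dissolving-metal reduction gives the thermodynamically preferred alcohol, and in the favoured cis-decalin conformer (C5 axial and C33 equatorial on ring B) the equatorial C3 hydroxyl is the one cis to the C7 methyl, since its epimer would clash 1,3-diaxially with C9.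

Step 15
Reactants: 20 racemic C3 alcohol
Product: 21 (3S)-alcohol, single enantiomer
Conditions: immobilised Burkholderia cepacia lipase, vinyl acetate, t-BuOMe, 35 °C, run just past half conversion; chromatography
Reagents that add atoms: none
Why: Lipase-catalysed acylation as a kinetic resolution, in which a secondary alcohol flanked by a large (CMe2) and a medium (CH2) group is acylated preferentially as its (R)-enantiomer, so the required (S)-alcohol is the one left behind and becomes enantiopure once conversion passes one half.

Step 16
Reactants: 21 (3S)-alcohol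
Product: 22 C3 methyl ether
Conditions: NaH, MeI, THF/DMF, 0 °C to rt
Reagents that add atoms: iodomethane, CI
Why: Williamson ether synthesis with the small electrophile MeI methylates the hindered equatorial alkoxide without affecting the ketal or the alkene.

Step 17
Reactants: 22 C3 methyl ether
Product: 24 C11 alcohol (H-32 and C11 hydroxyl on the face of the C7 methyl), via alkylborane 23 (not isolated)
Conditions: BH3·THF, THF, 0 °C to rt; then NaOH, H2O2, 0 °C to rt
Reagents that add atoms: hydrogen peroxide, OO
Why: Hydroboration–oxidation places boron on the less substituted C11 and delivers hydrogen to C32 from the convex face, anti to the axial C5 methylene, so H-32 ends cis to the C7 methyl and C31 cis to C5.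

Step 18
Reactants: 24 C11 alcohol
Product: 25 C11 ketone
Conditions: Dess–Martin periodinane, NaHCO3, CH2Cl2, 0 °C to rt
Reagents that add atoms: none
Why: Dess–Martin oxidation of the secondary alcohol proceeds under buffered neutral conditions that keep the ketal and should not epimerize C32.

Step 19
Reactants: 25 C11 ketone
Product: 27 tricyclic enone (C14 ketone, C13=C11), via 1,5-diketone 26 (not isolated)
Conditions: 2 M HCl, THF, rt; then NaOMe, MeOH, 60 °C
Reagents that add atoms: water, O
Why: Ketal hydrolysis followed by intramolecular aldol condensation of the methyl ketone carbon C13 onto the C11 ketone (the ring-forming half of a Robinson annulation) closes ring C, and C32 should stay in its more stable configuration with C31 equatorial on ring B.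

Step 20
Reactants: 27 tricyclic enone
Product: 28 West ketone (rings A–C, C14 ketone, C12 methyl cis to H-32)
Conditions: Me2CuLi (from MeLi and copper monoiodide), Et2O, −20 to 0 °C; aqueous NH4Cl
Reagents that add atoms: lithium dimethylcuprate, [Li+].C[Cu-]C
Why: Conjugate addition of the cuprate to the β,β-disubstituted enone delivers methyl axially to ring C from the face of H-32, the other face being blocked by the axial C5 methylene of ring A, which gives the cis B/C fusion as with simple octalones.

Step 21
Reactants: 28 West ketone; 12 East aldehyde
Product: 30 aldol adduct (C30–C28 bond, C28 carbinol), via lithium enolate 29 (not isolated)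
Conditions: LiN(i-Pr)2, THF, −78 °C; then 12, −78 °C; AcOH quench at −78 °C
Reagents that add atoms: none
Why: Aldol addition in which kinetic deprotonation occurs at C30 and not at C13, which is shielded by quaternary C11, and the non-enolizable aldehyde adds to the enolate face opposite the axial C32–C6 bond, so the new substituent at C30 should be equatorial.

Step 22
Reactants: 30 aldol adduct
Product: 31 C28 triethylsilyl ether
Conditions: Et3SiOTf, 2,6-lutidine, CH2Cl2, −78 to 0 °C
Reagents that add atoms: triethylsilyl triflate, CC[Si](CC)(CC)OS(=O)(=O)C(F)(F)F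
Why: Silylation of the hindered aldol hydroxyl with the reactive silyl triflate blocks retro-aldol cleavage during the organometallic addition that follows.

Step 23
Reactants: 31 C28 triethylsilyl ether; 32 vinylmagnesium bromide
Product: 33 C14 vinyl carbinol (hydroxyl cis to the C12 methyl and to C28)
Conditions: CH2=CHMgBr, anhydrous CeCl3, THF, −78 °C
Reagents that add atoms: none
Why: Organocerium 1,2-addition, in which the weakly basic vinylcerium reagent should add to the hindered ketone without enolization or β-elimination, and attacks equatorially, anti to the axial C12 methyl and trans to the C30 substituent, to give the axial C14 hydroxyl.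

Step 24
Reactants: 33 C14 vinyl carbinol
Product: 34 C14,C28 diol
Conditions: Bu4NF, THF, 0 °C to rt
Reagents that add atoms: none
Why: Fluoride-mediated desilylation removes the triethylsilyl ether while the benzyl ether stays, and since no ketone is present the basic medium cannot cause retro-aldol cleavage.

Step 25
Reactants: 34 diol
Product: 35 seco diene (C14 vinyl carbinol, C28 ketone, C18 vinyl, C22 benzyl ether)
Conditions: Dess–Martin periodinane, NaHCO3, CH2Cl2, 0 °C
Reagents that add atoms: none
Why: Dess–Martin oxidation acts on the only oxidizable alcohol (C28, since C14 is tertiary and O-22 is benzylated) under buffered conditions that should spare the β-hydroxy ketone from retro-aldol cleavage and from epimerization at C30.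

Step 26
Reactants: 35 seco diene
Product: 36 16,17-dehydro pentacycle (cycloheptene ring D, C22 benzyl ether)
Conditions: second-generation Grubbs catalyst RuCl2(=CHPh)(PCy3)(H2IMes) (10 mol%), 1,4-benzoquinone (20 mol%), toluene (0.002 M), 80 °C, argon sparge
Reagents that add atoms: none
Why: Ring-closing olefin metathesis, whose closest known class is cycloheptene formation from dienes that contain a tertiary allylic alcohol: the ruthenium alkylidene exchanges with one vinyl group, most likely the C14 vinyl whose hydroxyl assists loading, and the new carbene undergoes [2+2] cycloaddition and cycloreversion with the C18 vinyl group, forming C16=C17 and releasing ethylene. Ring D is closed in a seven-membered ring-closing step that can only give the cis alkene. No stereocentre is formed, since all ten are in place beforehand. The trans-diequatorial C14 vinyl and C30 acyl groups on ring C and the cis relationship of C28 and the vinyl group on ring E hold the two alkenes close together. The step needs cyclization to outrun dimerization and alkene migration, which high dilution, the fully substituted carbons C26 and C19 and the benzoquinone additive should secure. It also needs the β-hydroxy ketone to survive, which the neutral conditions allow.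

Step 27
Reactants: 36 16,17-dehydro pentacycle
Product: 37 target CNP0259231.1
Conditions: H2 (1 atm), Pd(OH)2/C, EtOAc/EtOH, rt
Reagents that add atoms: none
Why: Heterogeneous hydrogenation saturates the cis-disubstituted C16=C17 alkene and cleaves the benzyl ether by hydrogenolysis in the same operation, while the ketone, the tertiary alcohol and the methyl ether are inert and no stereocentre is created.

Compound list
1 | 4-methylpent-1-en-3-ol (racemic) | C=CC(O)C(C)C | starting material
2 | 4-methylpent-1-en-3-one | C=CC(=O)C(C)C | intermediate
3 | tert-butyldimethyl[(4-methylpenta-1,3-dien-3-yl)oxy]silane | C=CC(O[Si](C)(C)C(C)(C)C)=C(C)C | intermediate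
4 | citraconic anhydride | CC1=CC(=O)OC1=O | starting material
5 | cis-fused anhydride, silyl enol ether at C22 (racemic) | O=C1[C@@]2(C)CC=C(O[Si](C)(C)C(C)(C)C)C(C)(C)[C@H]2C(=O)O1 | intermediate
6 | lactone silyl enol ether (racemic, not isolated) | C1[C@@]2(C)CC=C(O[Si](C)(C)C(C)(C)C)C(C)(C)[C@H]2C(=O)O1 | intermediate
7 | keto lactone (racemic) | C1[C@@]2(C)CCC(=O)C(C)(C)[C@H]2C(=O)O1 | intermediate
8 | hydroxy lactone, C22 (R) | C1[C@@]2(C)CC[C@@H](O)C(C)(C)[C@H]2C(=O)O1 | intermediate
9 | benzyl ether lactone | C1[C@@]2(C)CC[C@@H](OCc3ccccc3)C(C)(C)[C@H]2C(=O)O1 | intermediate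
10 | lactol (anomers) | C1[C@@]2(C)CC[C@@H](OCc3ccccc3)C(C)(C)[C@H]2C(O)O1 | intermediate
11 | alkenol (C18 vinyl, C28 hydroxymethyl) | OC[C@@]1(C)CC[C@@H](OCc2ccccc2)C(C)(C)[C@H]1C=C | intermediate
12 | East aldehyde | O=C[C@@]1(C)CC[C@@H](OCc2ccccc2)C(C)(C)[C@H]1C=C | intermediate
13 | 2-methylcyclohex-2-en-1-one | CC1=CCCCC1=O | starting material
14 | cis-fused bicyclic ketone, silyl enol ether at C3 (racemic) | CC(C)(C)[Si](C)(C)OC1=CC[C@@]2(C)[C@H](CCCC2=O)C1(C)C | intermediate
15 | enol triflate (racemic) | CC(C)(C)[Si](C)(C)OC1=CC[C@@]2(C)[C@H](CCC=C2OS(=O)(=O)C(F)(F)F)C1(C)C | intermediate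
16 | 2-(2-bromoethyl)-2-methyl-1,3-dioxolane | CC1(CCBr)OCCO1 | starting material
17 | [2-(2-methyl-1,3-dioxolan-2-yl)ethyl]zinc bromide (not isolated) | CC1(CC[Zn]Br)OCCO1 | intermediate
18 | coupled diene (racemic) | CC(C)(C)[Si](C)(C)OC1=CC[C@@]2(C)[C@H](CCC=C2CCC3(C)OCCO3)C1(C)C | intermediate
19 | ring A ketone (racemic) | O=C1CC[C@@]2(C)[C@H](CCC=C2CCC3(C)OCCO3)C1(C)C | intermediate
20 | C3 alcohol (racemic) | O[C@H]1CC[C@@]2(C)[C@H](CCC=C2CCC3(C)OCCO3)C1(C)C | intermediate
21 | (3S)-alcohol, single enantiomer | O[C@H]1CC[C@@]2(C)[C@H](CCC=C2CCC3(C)OCCO3)C1(C)C | intermediate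
22 | C3 methyl ether | CO[C@H]1CC[C@@]2(C)[C@H](CCC=C2CCC3(C)OCCO3)C1(C)C | intermediate
23 | C11 alkylborane (not isolated) | CO[C@H]1CC[C@@]2(C)[C@H](CC[C@H](B)[C@H]2CCC3(C)OCCO3)C1(C)C | intermediate
24 | C11 alcohol | CO[C@H]1CC[C@@]2(C)[C@H](CC[C@H](O)[C@H]2CCC3(C)OCCO3)C1(C)C | intermediate
25 | C11 ketone | CO[C@H]1CC[C@@]2(C)[C@H](CCC(=O)[C@H]2CCC3(C)OCCO3)C1(C)C | intermediate
26 | 1,5-diketone (not isolated) | CO[C@H]1CC[C@@]2(C)[C@H](CCC(=O)[C@H]2CCC(C)=O)C1(C)C | intermediate
27 | tricyclic enone | CO[C@H]1CC[C@@]2(C)[C@H](CCC3=CC(=O)CC[C@H]32)C1(C)C | intermediate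
28 | West ketone | CO[C@H]1CC[C@@]2(C)[C@H](CC[C@@]3(C)CC(=O)CC[C@H]32)C1(C)C | intermediate
29 | lithium enolate of 28 (C14–O, C14=C30; not isolated) | CO[C@H]1CC[C@@]2(C)[C@H](CC[C@@]3(C)CC(O[Li])=CC[C@H]32)C1(C)C | intermediate
30 | aldol adduct | CO[C@H]1CC[C@@]2(C)[C@H](CC[C@@]3(C)CC(=O)[C@H](C(O)[C@@]5(C)CC[C@@H](OCc4ccccc4)C(C)(C)[C@H]5C=C)C[C@H]32)C1(C)C | intermediate
31 | C28 triethylsilyl ether | CO[C@H]1CC[C@@]2(C)[C@H](CC[C@@]3(C)CC(=O)[C@H](C(O[Si](CC)(CC)CC)[C@@]5(C)CC[C@@H](OCc4ccccc4)C(C)(C)[C@H]5C=C)C[C@H]32)C1(C)C | intermediate
32 | vinylmagnesium bromide | C=C[Mg]Br | starting material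
33 | C14 vinyl carbinol | CO[C@H]1CC[C@@]2(C)[C@H](CC[C@@]3(C)C[C@@](O)(C=C)[C@H](C(O[Si](CC)(CC)CC)[C@@]5(C)CC[C@@H](OCc4ccccc4)C(C)(C)[C@H]5C=C)C[C@H]32)C1(C)C | intermediate
34 | C14,C28 diol | CO[C@H]1CC[C@@]2(C)[C@H](CC[C@@]3(C)C[C@@](O)(C=C)[C@H](C(O)[C@@]5(C)CC[C@@H](OCc4ccccc4)C(C)(C)[C@H]5C=C)C[C@H]32)C1(C)C | intermediate
35 | seco diene (metathesis precursor, C22 benzyl ether) | CO[C@H]1CC[C@@]2(C)[C@H](CC[C@@]3(C)C[C@@](O)(C=C)[C@H](C(=O)[C@@]5(C)CC[C@@H](OCc4ccccc4)C(C)(C)[C@H]5C=C)C[C@H]32)C1(C)C | intermediate
36 | 16,17-dehydro pentacycle, C22 benzyl ether | CO[C@H]1CC[C@@]2(C)[C@H](CC[C@@]3(C)C[C@@]4(O)C=C[C@@H]5C(C)(C)[C@H](OCc6ccccc6)CC[C@]5(C)C(=O)[C@@H]4C[C@H]32)C1(C)C | intermediate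
37 | CNP0259231.1 | CO[C@H]1CC[C@@]2(C)[C@H](CC[C@@]3(C)C[C@@]4(O)CC[C@@H]5C(C)(C)[C@H](O)CC[C@]5(C)C(=O)[C@@H]4C[C@H]32)C1(C)C | target

Total step count: 27. Longest linear sequence: 20 steps (steps 1, 2, 10–27); the East branch (steps 3–9) joins at step 21.

Steps most likely to fail

Step 26. Both vinyl groups sit next to fully substituted carbons, so loading of the catalyst may be slow, and intermolecular metathesis or catalyst decay may then outrun ring closure. The fallback is a relay ring-closing metathesis that sets out from 31 and returns to the route at 36. (E)-Hepta-1,6-dien-1-yllithium (from the iodide and t-BuLi), transmetallated with CeCl3, is added to 31 in place of the vinyl reagent and should give the relay carbinol F1. Bu4NF then frees the C28 alcohol to give the relay diol F2, and Dess–Martin oxidation gives the relay ketone F3. With the same ruthenium catalyst, initiation occurs at the unhindered terminal alkene, loss of cyclopentene places the metal on C16 intramolecularly, and closure onto the C18 vinyl group gives 36.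

Step 21. The lithium aldolate formed from two hindered partners may form slowly or revert by retro-aldol cleavage before the quench, letting the enolate equilibrate. The fallback is a Mukaiyama aldol addition that sets out from 28 and returns at 30. The kinetic enolate is trapped with Me3SiCl to give the trimethylsilyl enol ether F4, which is combined with 12 and BF3·OEt2 in CH2Cl2 at −78 °C; silyl transfer makes the addition irreversible.

Step 5. The rate difference between the two ketone enantiomers may be too small, so the hydroxy lactone would be carried on with eroded enantiomeric purity. The fallback is a classical resolution that sets out from 7 and returns at 8. NaBH4 in MeOH reduces racemic 7 from the convex face to the racemic hydroxy lactone F5. Esterification with (S)-O-methylmandelic acid (dicyclohexylcarbodiimide, 4-dimethylaminopyridine) gives diastereomeric esters that are separated by chromatography or crystallization. The ester of the required enantiomer, mandelate F6, is then cleaved with LiOH, and acidification re-closes the lactone to 8.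

Further compounds
F1 | step 26 | relay carbinol (C14 (E)-hepta-1,6-dienyl, C28 triethylsilyl ether) | CO[C@H]1CC[C@@]2(C)[C@H](CC[C@@]3(C)C[C@@](O)(/C=C/CCCC=C)[C@H](C(O[Si](CC)(CC)CC)[C@@]5(C)CC[C@@H](OCc4ccccc4)C(C)(C)[C@H]5C=C)C[C@H]32)C1(C)C
F2 | step 26 | relay diol | CO[C@H]1CC[C@@]2(C)[C@H](CC[C@@]3(C)C[C@@](O)(/C=C/CCCC=C)[C@H](C(O)[C@@]5(C)CC[C@@H](OCc4ccccc4)C(C)(C)[C@H]5C=C)C[C@H]32)C1(C)C
F3 | step 26 | relay ketone | CO[C@H]1CC[C@@]2(C)[C@H](CC[C@@]3(C)C[C@@](O)(/C=C/CCCC=C)[C@H](C(=O)[C@@]5(C)CC[C@@H](OCc4ccccc4)C(C)(C)[C@H]5C=C)C[C@H]32)C1(C)C
F4 | step 21 | trimethylsilyl enol ether of 28 (C14=C30) | CO[C@H]1CC[C@@]2(C)[C@H](CC[C@@]3(C)CC(O[Si](C)(C)C)=CC[C@H]32)C1(C)C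
F5 | step 5 | racemic hydroxy lactone (one enantiomer drawn) | C1[C@@]2(C)CC[C@@H](O)C(C)(C)[C@H]2C(=O)O1
F6 | step 5 | (S)-O-methylmandelate of 8 | C1[C@@]2(C)CC[C@@H](OC(=O)[C@@H](OC)c3ccccc3)C(C)(C)[C@H]2C(=O)O1
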